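## The problem

The target 25 is a bicyclo[6.2.1] lactone. Its nine-membered carbocycle, ring A (C1–C9), is bridged between C7 and C9 by O–C10(=O), so that C7, C8 and C9 also belong to a γ-lactone. Ring A carries a conjugated triene: the exocyclic Z enol acetate C1=C11, the Z alkene C2=C3 and the E, trisubstituted alkene C4=C5 (methyl on C5). Four stereocentres must be set: C7 (S), C8 (R) and C9 (S) on the lactone, and C12 (S) in the 6-methylhept-5-en-2-yl chain on C8. C12 is acyclic and is best bought. It cannot be trusted to control its neighbour C8, so C8 needs an external control element. C8 can then direct C7 (trans, Felkin–Anh) and C9 (trans alkylation), and the bridge locks the cis C7/C9 relationship. A nine-membered ring holding an E alkene resists end-to-end closure (entropy, transannular strain). The enol acetate, the strained E alkene inside the triene, the lactone and the trisubstituted side-chain alkene rule out strong acid, hydroxide, hydride, ozone, peracid and dissolving metal late in the route. The enabling feature is the Z,E-diene C2=C3–C4=C5 next to C1, which can be a ketone: one Z and one E alkene in a ring is what conrotatory opening of a cis-fused cyclobutene across C2 and C5 delivers, and deleting C3 and C4 leaves a seven-membered enone (C1, C2, C5, C6, C7, C8, C9) that is easy to make.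

## Retrosynthesis

**25 ⇒ 24.** The C11–O acetyl bond and the C11=C1 π bond are removed together: 25 is the O-acetylated extended enolate of aldehyde 24. This takes away the most labile group and one alkene geometry. The forward step must acylate on oxygen and place the acetoxy group syn to C9.

**24 ⇒ 23 ⇒ 21 ⇒ 20.** The C1–C11 bond is cut by a one-carbon homologation of ketone 20 (methylenation to 21, anti-Markovnikov hydration to 23, oxidation to 24). C1 is kept as a ketone up to this point because the ring expansion needs an acyl group at C2 for rate and for direction of rotation. The forward steps need a non-basic methylenation and a hydroboration that picks the one 1,1-disubstituted alkene out of four.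

**20 ⇒ 19 (key disconnection).** The C2=C3 and C4=C5 π bonds are traded for the C2–C5 σ bond and a C3=C4 π bond, giving cyclobutene 19. Against closures of ring A at C9–C1 or C3–C4, this cut needs no medium-ring cyclisation and creates both ring alkene geometries in one stereospecific event. The precursor contains only a seven-membered carbocycle. The forward reaction must rotate the C1 acyl group inward, lie on the open side of the electrocyclic equilibrium and leave the E alkene intact.

**19 ⇒ 17 + 18.** The C2–C3 and C4–C5 bonds are cut: a [2+2] photocycloaddition of enone 17 with acetylene (18). The alkyne is symmetric, so there is no regiochemistry, and both new stereocentres vanish in the next step, so facial selectivity is not critical. The forward step must capture the enone triplet efficiently and avoid secondary photochemistry.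

**17 ⇒ 16 ⇒ 15 ⇒ 12 + 13.** The C2=C5 alkene is cut by ring-closing metathesis and the C9–C1 bond by an aldol reaction of lactone 12 with acrolein (13). Metathesis is run on allylic alcohol 15, not on a polymerisation-prone vinyl ketone. Bridging needs C7 and C9 cis, which follows from aldol attack anti to the C8 substituent. The precursor is a monocyclic trans-4,5-disubstituted butyrolactone.

**12 ⇒ 11 ⇒ 9.** The lactone C10–O bond and the C6–C7 bond are cut: methallylation of aldehyde 9, then lactonisation. The addition must occur on the Si face to give (S)-C7; reagent control and Felkin–Anh control point the same way.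

**9 ⇒ 8 ⇒ 7 ⇒ 4 + 5; 4 ⇒ 1 + 2.** The C8–C9 bond is cut as an auxiliary-controlled alkylation of imide 4 with tert-butyl bromoacetate (5). The imide comes from (S)-citronellic acid (1), which supplies C12 and the side chain, and oxazolidinone 2. Direct α-alkylation of the corresponding aldehyde would be shorter but would leave C8 to weak 1,2-induction from C12.

## Roads not taken

**Alternative 1:** Cut at C9–C1. An open-chain lactone A1, with a Z-alkenyl iodide at the end of the C7 side chain, would be cyclised by Pd-catalysed enolate alkenylation (Pd2(dba)3, bulky phosphine, LiN(SiMe3)2) to give A2, ring A with C1=C2 and C4=C5 alkenes and C11 as a silyl ether.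
- Merits: the E C4=C5 geometry is fixed in open-chain chemistry before cyclisation; C11 is oxygenated from the start; no photochemistry is needed.
- Weak points: a nine-membered ring is closed through a ten-membered palladacycle; the strong amide base can dehydrohalogenate the Z-alkenyl iodide or cause Claisen condensation of the lactone; A2 is a skipped diene and needs desilylation, oxidation to the enal and γ-deprotonation/O-acetylation, so the C2=C3 geometry is created only at the end; A1 needs a long linear sequence with two defined alkenes.
- Comparison: this road is safer for the E alkene and avoids the chemoselective hydroboration. The chosen plan sets against it ring expansion in place of medium-ring closure and the formation of both diene alkenes in one step.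

**Alternative 2:** Cut at C3–C4. The bis(alkenyl iodide) A3 would be closed with stoichiometric zerovalent nickel (Ni(cod)2, PPh3) to give the Z,E-diene A4 with both geometries retained.
- Merits: the diene is formed directly with defined geometry; A4 is the silyl ether of one C1 epimer of alcohol 23, so the endgame is two steps shorter than here and needs no ketone chemistry.
- Weak points: the reductive elimination must pass through a strained nickelacycle containing an E-alkenyl unit; intermolecular coupling and proto-deiodination compete; the reagent is air-sensitive and stoichiometric; A3 requires a Z-alkenyl iodide next to a C1 stereocentre that is later erased, plus an E-2-methylalkenyl iodide.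
- Comparison: this road is equal or better in endgame economy and geometric certainty. The chosen plan answers with a much shorter approach to the cyclisation precursor (ten steps to 19 from commodity materials) and no medium-ring closure.

**Alternative 3:** Cut at C1–C2 by ring contraction. The ten-membered dienyl carbinol mesylate A5 would undergo an Et3Al-promoted semipinacol shift of C2 from C11 to C1, giving aldehyde A6.
- Merits: A6 is one C1 epimer of aldehyde 24, so only the enol acetylation remains, the best endgame of all four plans; alkenyl groups migrate readily and stereospecifically.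
- Weak points: the medium-ring problem is only moved to A5, a ten-membered Z,E-dienyl carbinol with two extra stereocentres; the migrating bond must be anti-periplanar to the mesylate, which the ring may not allow; epoxide formation, hydride shift and allylic ionisation compete under the aluminium Lewis acid.
- Comparison: this road has the better endgame and a weaker front end. The chosen plan offers an easily made seven-membered precursor.

Key step: step 11

Assumption: the carbinol configuration in 15 and 16 and the C1 configuration in 22–24 are left unassigned because both centres become sp2 carbon later. Step 10 is drawn for addition anti to the lactone bridge; either cis-fused adduct would open to the same dienone. Target numbering (C1–C12) is used in the descriptions.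

## Route

Step 1
Reactants: 1 (S)-citronellic acid [(3S)-3,7-dimethyloct-6-enoic acid]; 2 (S)-4-benzyloxazolidin-2-one
Product: 4 (4S)-4-benzyl-3-[(3S)-3,7-dimethyloct-6-enoyl]oxazolidin-2-one, via mixed pivalic anhydride 3 (not isolated)
Conditions: t-BuCOCl, Et3N, THF, −20 °C; then LiCl, 2, −20 °C → rt
Reagents that add atoms: none
Why: Mixed-anhydride N-acylation of an Evans oxazolidinone (LiCl/Et3N activation); no stereocentre is touched, and C12 comes unchanged from 1.

Step 2
Reactants: 4; 5 tert-butyl bromoacetate
Product: 7 tert-butyl (3S,4S)-3-[(4S)-4-benzyl-2-oxooxazolidine-3-carbonyl]-4,8-dimethylnon-7-enoate, via sodium Z-enolate 6 (not isolated)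
Conditions: NaN(SiMe3)2, THF, −78 °C; then 5, −78 → −40 °C
Reagents that add atoms: none
Why: Evans asymmetric alkylation: the chelated Z-enolate is alkylated on the face opposite the benzyl group, which sets C8 (C3 of the ester) as needed. The auxiliary overrides the neighbouring C12 centre, and bromoacetates are reactive enough for β-branched imides.

Step 3
Reactants: 7
Product: 8 tert-butyl (3S,4S)-3-(hydroxymethyl)-4,8-dimethylnon-7-enoate
Conditions: LiBH4, MeOH (1 equiv), Et2O, 0 °C
Reagents that add atoms: none
Why: Reductive cleavage of the auxiliary: the imide carbonyl is reduced much faster than the tert-butyl ester, C8 is not enolised, and 2 is recovered.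

Step 4
Reactants: 8
Product: 9 tert-butyl (3S,4S)-3-formyl-4,8-dimethylnon-7-enoate
Conditions: Dess–Martin periodinane, NaHCO3, CH2Cl2, 0 °C → rt
Reagents that add atoms: none
Why: Buffered Dess–Martin oxidation should give the α-branched aldehyde without epimerising C8 or touching the alkene and ester; 9 is used at once.

Step 5
Reactants: 9
Product: 11 tert-butyl (3S,4S)-3-[(1S)-1-hydroxy-3-methylbut-3-en-1-yl]-4,8-dimethylnon-7-enoate, via diisopinocampheylborinate 10 (not isolated)
Conditions: (−)-Ipc2BOMe [from (+)-α-pinene], CH2=C(CH3)CH2MgCl, Et2O, −78 °C → rt; then 9, −78 °C; then NaOAc (aq), H2O2, 0 °C → rt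
Reagents that add atoms: B-(2-methylallyl)diisopinocampheylborane, made in the flask, C=C(C)CB([C@@H]1C[C@@H]2C[C@H]([C@H]1C)C2(C)C)[C@@H]1C[C@@H]2C[C@H]([C@H]1C)C2(C)C
Why: Brown asymmetric methallylboration through a closed chair transition state: this enantiomer of the reagent adds to the Si face of 9 and creates (S)-C7. This is also the Felkin–Anh sense when the C12 branch is the large α-substituent, so reagent and substrate control reinforce each other.

Step 6
Reactants: 11
Product: 12 (4S,5S)-5-(2-methylprop-2-en-1-yl)-4-[(2S)-6-methylhept-5-en-2-yl]oxolan-2-one (4,5-trans)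
Conditions: p-TsOH·H2O (5 mol%), CH2Cl2, rt
Reagents that add atoms: none
Why: Acid-catalysed γ-lactonisation (intramolecular transesterification) with loss of tert-butanol; the C7–O bond is not broken, so the trans C7/C8 relationship is carried over.

Step 7
Reactants: 12; 13 acrolein
Product: 15 (3S,4R,5S)-3-(1-hydroxyprop-2-en-1-yl)-5-(2-methylprop-2-en-1-yl)-4-[(2S)-6-methylhept-5-en-2-yl]oxolan-2-one (carbinol epimers), via lithium lactone enolate 14 (not isolated)
Conditions: LiN(iPr)2, THF, −78 °C; then 13, −78 °C; NH4Cl (aq)
Reagents that add atoms: none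
Why: Aldol 1,2-addition of the lactone enolate to acrolein: the electrophile enters anti to the C8 substituent, so the C9 branch is trans to C8 and cis to the C7 methallyl group, as bridging requires.

Step 8
Reactants: 15
Product: 16 (1S,6S,9R)-2-hydroxy-4-methyl-9-[(2S)-6-methylhept-5-en-2-yl]-7-oxabicyclo[4.2.1]non-3-en-8-one (C2 epimers)
Conditions: second-generation Grubbs catalyst (H2IMes)(PCy3)Cl2Ru=CHPh (5 mol%), 1,4-benzoquinone (10 mol%), CH2Cl2 (2 mM), 40 °C
Reagents that add atoms: none
Why: Ring-closing metathesis of the vinyl carbinol with the 1,1-disubstituted methallyl alkene closes the seven-membered ring across the cis C7/C9 positions and forms the trisubstituted C2=C5 alkene. The side-chain alkene is slower and would give an eight-membered ring; benzoquinone suppresses Ru–H isomerisation of the allylic alcohol.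

Step 9
Reactants: 16
Product: 17 (1S,6S,9R)-4-methyl-9-[(2S)-6-methylhept-5-en-2-yl]-7-oxabicyclo[4.2.1]non-3-ene-2,8-dione (lactone-bridged 3-methylcyclohept-2-enone)
Conditions: Dess–Martin periodinane, NaHCO3, CH2Cl2, rt
Reagents that add atoms: none
Why: Dess–Martin oxidation of the allylic alcohol to the enone; C9 is a bridgehead between two carbonyls whose enolisation is disfavoured in this bicycle, so it is configurationally secure.

Step 10
Reactants: 17; 18 acetylene
Product: 19 lactone-bridged bicyclo[5.2.0]non-8-en-2-one: cyclobutene (C3=C4) cis-fused at C2 and C5 on the face of the seven-membered ring opposite the lactone bridge, H on C2 and CH3 on C5 syn to the bridge (2S,5R,7S,8R,9S,12S)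
Conditions: HC≡CH (saturated), acetone, hν (350 nm, uranium-glass filter), −70 °C, to partial conversion
Reagents that add atoms: none
Why: Enone–alkyne [2+2] photocycloaddition from the enone triplet through a 1,4-biradical. The lactone bridge restrains the seven-membered ring, which should curb the E/Z isomerisation that deactivates free cycloheptenones, and it screens one face. Long-wavelength light and partial conversion limit 1,3-acyl shift of the β,γ-unsaturated ketone product.

Step 11
Reactants: 19
Product: 20 (1S,3Z,5E,8S,11R)-6-methyl-11-[(2S)-6-methylhept-5-en-2-yl]-9-oxabicyclo[6.2.1]undeca-3,5-diene-2,10-dione [(2Z,4E)-dienone, C1 ketone, in target numbering]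
Conditions: ZnI2 (1.0 equiv), ClCH2CH2Cl, 60 °C, dark; cold NaHCO3 (aq) quench
Reagents that add atoms: none
Why: Thermally allowed conrotatory 4π electrocyclic ring opening: the C2–C5 σ bond and the C3=C4 π bond reorganise into the C2=C3 and C4=C5 π bonds, so the bond shared by the four- and seven-membered rings disappears. The closest known reaction type is the thermal or Lewis-acid-assisted opening of enone–alkyne photoadducts (cis-bicyclo[n.2.0]alkenones) to cis,trans-cycloalkadienones, a two-carbon ring expansion. Ring A is therefore not closed end to end; it arises by expansion of the seven-membered ring to nine within the lactone-bridged frame, which avoids a medium-ring cyclisation. No stereocentre is created: C2 and C5 become sp2, and C7, C8, C9 and C12 are untouched. Because the ring fusion is cis, conrotation turns one ring bond inward and one outward, so one Z and one E ring alkene must result; the selectivity needed is the torquoselectivity that sends the C1 acyl group inward at C2 (Z C2=C3) and hence C6 outward at C5 (E C4=C5). Coordination of ZnI2 to the C1 ketone makes the acyl group a strong π-acceptor that prefers inward rotation and lowers the barrier, while at C5 the two alkyl groups (CH3 and C6) are nearly equivalent. The alternative (2E,4Z) isomer would contain a twisted E-enone and can return through 19, so kinetic and thermodynamic preferences point the same way. Cyclobutene strain release, dienone conjugation and the stronger binding of the Lewis acid to the vinylogous carbonyl of 20 drive the opening; a mild Lewis acid and moderate temperature are chosen so that the E alkene does not relax to Z through the polarised dienone complex or by [1,5]-hydrogen shift.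

Step 12
Reactants: 20
Product: 21 (1S,3Z,5E,8S,11R)-6-methyl-2-methylidene-11-[(2S)-6-methylhept-5-en-2-yl]-9-oxabicyclo[6.2.1]undeca-3,5-dien-10-one
Conditions: Zn, CH2Br2, TiCl4, THF, 0 °C (reagent preformed); then 20, CH2Cl2, 0 °C → rt
Reagents that add atoms: dibromomethane, BrCBr
Why: Takai–Lombardo methylenation: the non-basic gem-dimetallic reagent methylenates hindered, conjugated ketones without touching the lactone, deprotonating C9 or adding in a conjugate sense.

Step 13
Reactants: 21
Product: 23 (3Z,5E)-2-(hydroxymethyl)-6-methyl-11-[(2S)-6-methylhept-5-en-2-yl]-9-oxabicyclo[6.2.1]undeca-3,5-dien-10-one (C7, C8, C9 as in 21; C1 of target numbering unassigned), via B-alkyl-9-BBN adduct 22 (not isolated)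
Conditions: 9-BBN (1.1 equiv), THF, 0 °C → rt; then NaOAc (aq), H2O2, 0 °C
Reagents that add atoms: hydrogen peroxide, OO
Why: Hydroboration–oxidation: 9-BBN adds anti-Markovnikov to the only terminal 1,1-disubstituted alkene (boron on C11), much faster than to the trisubstituted and internal alkenes; buffered oxidation spares the lactone, and the new C1 centre is erased in step 15.

Step 14
Reactants: 23
Product: 24 (3Z,5E)-6-methyl-11-[(2S)-6-methylhept-5-en-2-yl]-10-oxo-9-oxabicyclo[6.2.1]undeca-3,5-diene-2-carbaldehyde (C1 of target numbering unassigned)
Conditions: Dess–Martin periodinane, NaHCO3, CH2Cl2, 0 °C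
Reagents that add atoms: none
Why: Buffered Dess–Martin oxidation of the primary alcohol should give the β,γ-unsaturated aldehyde without moving the diene into conjugation; 24 is used directly.

Step 15
Reactants: 24
Product: 25 target, [(Z)-[(1S,3Z,5E,8S,11R)-6-methyl-11-[(2S)-6-methylhept-5-en-2-yl]-10-oxo-9-oxabicyclo[6.2.1]undeca-3,5-dien-2-ylidene]methyl] acetate
Conditions: Ac2O, Et3N, DMAP (cat.), CH2Cl2, 0 °C → rt
Reagents that add atoms: acetic anhydride, CC(=O)OC(C)=O
Why: Dienol acetylation: amine-mediated enolisation of the doubly activated C1–H gives the extended enolate, which is O-acetylated by the N-acetylpyridinium salt, forming C11=C1 and erasing the C1 centre. The Z isomer (acetoxy syn to C9–H, away from the plane of the C2=C3 bond) is the one wanted; its preference is expected to be modest and the isomers are to be separated.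

## Compound list

1 | (S)-citronellic acid | OC(=O)C[C@@H](C)CCC=C(C)C | starting material
2 | (S)-4-benzyloxazolidin-2-one | O=C1OC[C@H](Cc2ccccc2)N1 | starting material
3 | mixed pivalic anhydride of 1 | CC(C)(C)C(=O)OC(=O)C[C@@H](C)CCC=C(C)C | intermediate
4 | (4S)-4-benzyl-3-[(3S)-3,7-dimethyloct-6-enoyl]oxazolidin-2-one | O=C(C[C@@H](C)CCC=C(C)C)N1[C@@H](Cc2ccccc2)COC1=O | intermediate
5 | tert-butyl bromoacetate | CC(C)(C)OC(=O)CBr | starting material
6 | sodium Z-enolate of 4 | [Na+].[O-]/C(=C\[C@@H](C)CCC=C(C)C)N1[C@@H](Cc2ccccc2)COC1=O | intermediate
7 | tert-butyl (3S,4S)-3-[(4S)-4-benzyl-2-oxooxazolidine-3-carbonyl]-4,8-dimethylnon-7-enoate | CC(C)(C)OC(=O)C[C@H](C(=O)N1[C@@H](Cc2ccccc2)COC1=O)[C@@H](C)CCC=C(C)C | intermediate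
8 | tert-butyl (3S,4S)-3-(hydroxymethyl)-4,8-dimethylnon-7-enoate | CC(C)(C)OC(=O)C[C@H](CO)[C@@H](C)CCC=C(C)C | intermediate
9 | tert-butyl (3S,4S)-3-formyl-4,8-dimethylnon-7-enoate | CC(C)(C)OC(=O)C[C@H](C=O)[C@@H](C)CCC=C(C)C | intermediate
10 | diisopinocampheylborinate of 11 | CC(C)(C)OC(=O)C[C@H]([C@@H](OB([C@@H]1C[C@@H]2C[C@H]([C@H]1C)C2(C)C)[C@@H]1C[C@@H]2C[C@H]([C@H]1C)C2(C)C)CC(C)=C)[C@@H](C)CCC=C(C)C | intermediate
11 | tert-butyl (3S,4S)-3-[(1S)-1-hydroxy-3-methylbut-3-en-1-yl]-4,8-dimethylnon-7-enoate | CC(C)(C)OC(=O)C[C@H]([C@@H](O)CC(C)=C)[C@@H](C)CCC=C(C)C | intermediate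
12 | (4S,5S)-5-(2-methylprop-2-en-1-yl)-4-[(2S)-6-methylhept-5-en-2-yl]oxolan-2-one | C=C(C)C[C@@H]1OC(=O)C[C@H]1[C@@H](C)CCC=C(C)C | intermediate
13 | acrolein | C=CC=O | starting material
14 | lithium enolate of 12 | [Li+].[O-]C1=C[C@@H]([C@@H](C)CCC=C(C)C)[C@H](CC(C)=C)O1 | intermediate
15 | (3S,4R,5S)-3-(1-hydroxyprop-2-en-1-yl)-5-(2-methylprop-2-en-1-yl)-4-[(2S)-6-methylhept-5-en-2-yl]oxolan-2-one | C=CC(O)[C@H]1C(=O)O[C@@H](CC(C)=C)[C@@H]1[C@@H](C)CCC=C(C)C | intermediate
16 | (1S,6S,9R)-2-hydroxy-4-methyl-9-[(2S)-6-methylhept-5-en-2-yl]-7-oxabicyclo[4.2.1]non-3-en-8-one | OC1C=C(C)C[C@@H]2OC(=O)[C@H]1[C@H]2[C@@H](C)CCC=C(C)C | intermediate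
17 | (1S,6S,9R)-4-methyl-9-[(2S)-6-methylhept-5-en-2-yl]-7-oxabicyclo[4.2.1]non-3-ene-2,8-dione | O=C1C=C(C)C[C@@H]2OC(=O)[C@H]1[C@H]2[C@@H](C)CCC=C(C)C | intermediate
18 | acetylene | C#C | starting material
19 | lactone-bridged bicyclo[5.2.0]non-8-en-2-one (cis-fused cyclobutene photoadduct) | O=C1[C@H]3C=C[C@@]3(C)C[C@@H]2OC(=O)[C@H]1[C@H]2[C@@H](C)CCC=C(C)C | intermediate
20 | (1S,3Z,5E,8S,11R)-6-methyl-11-[(2S)-6-methylhept-5-en-2-yl]-9-oxabicyclo[6.2.1]undeca-3,5-diene-2,10-dione | O=C1/C=C\C=C(/C)C[C@@H]2OC(=O)[C@H]1[C@H]2[C@@H](C)CCC=C(C)C | intermediate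
21 | (1S,3Z,5E,8S,11R)-6-methyl-2-methylidene-11-[(2S)-6-methylhept-5-en-2-yl]-9-oxabicyclo[6.2.1]undeca-3,5-dien-10-one | C=C1/C=C\C=C(/C)C[C@@H]2OC(=O)[C@H]1[C@H]2[C@@H](C)CCC=C(C)C | intermediate
22 | B-alkyl-9-BBN adduct of 21 (boron on C11) | C(B1C2CCCC1CCC2)C3/C=C\C=C(/C)C[C@@H]4OC(=O)[C@H]3[C@H]4[C@@H](C)CCC=C(C)C | intermediate
23 | (3Z,5E)-2-(hydroxymethyl)-6-methyl-11-[(2S)-6-methylhept-5-en-2-yl]-9-oxabicyclo[6.2.1]undeca-3,5-dien-10-one | OCC1/C=C\C=C(/C)C[C@@H]2OC(=O)[C@H]1[C@H]2[C@@H](C)CCC=C(C)C | intermediate
24 | (3Z,5E)-6-methyl-11-[(2S)-6-methylhept-5-en-2-yl]-10-oxo-9-oxabicyclo[6.2.1]undeca-3,5-diene-2-carbaldehyde | O=CC1/C=C\C=C(/C)C[C@@H]2OC(=O)[C@H]1[C@H]2[C@@H](C)CCC=C(C)C | intermediate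
25 | target enol acetate | CC(=O)O/C=C1/C=C\C=C(/C)C[C@@H]2OC(=O)[C@H]1[C@H]2[C@@H](C)CCC=C(C)C | target

## Step count and risks

Total steps: 15. Longest linear sequence: 15 steps (1 → 25).

**Step 11 (key step).** Two things are most likely to go wrong. The electrocyclic equilibrium may stall on the bicyclic side, because the unsubstituted bicyclo[5.2.0]nonene/cis,trans-cyclononadiene pair is close to thermoneutral and only conjugation, the C5 methyl group and Lewis-acid binding tip it. The Lewis acid may also cause geometric relaxation of the strained E alkene through the polarised dienone complex. Fallback, from 19 back to 20: Lewis-acid steering is given up for thermodynamic selection. Compound 19 is heated without additive in toluene or xylene in base-washed glass. Only the conrotatory manifold is then open, the two cis,trans isomers interconvert through 19, and the less strained (2Z,4E)-dienone 20 should accumulate. Material that relaxes to the (2Z,4Z)-dienone F1 is not lost: direct irradiation of a cyclic cis,cis-2,4-dienone closes it disrotatorily to the cis-fused cyclobutene, that is back to 19, which is fed in again.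

**Step 10.** Inefficient capture of the enone triplet by a gaseous, weakly reactive alkyne and secondary 1,3-acyl shift of the product are the likely failures. Fallback, from 17 back to 19: (E)-1,2-dichloroethene, an established acetylene surrogate, is used as the 2π partner to give the dichlorocyclobutane F2, which is no longer a β,γ-unsaturated ketone. The ketone is masked as its dioxolane F3 (ethylene glycol, p-TsOH). Reductive 1,2-elimination with NaC10H8 (sodium naphthalenide, inverse addition, −78 °C) gives the cyclobutene ketal F4; mild aqueous acid then returns 19.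

**Step 8.** Redox isomerisation of the allylic alcohol by ruthenium hydrides, or slow closure of the bridged ring so that intermolecular metathesis or reaction at the side-chain alkene competes, may erode the cyclisation. Fallback, from 15 back to 17: the oxidation is done first (Dess–Martin periodinane) to give the vinyl ketone F5. F5 cannot isomerise in that way, and its C9 centre equilibrates freely, so all material can reach the cis arrangement. Ring-closing metathesis of this enone-type diene then gives 17 directly.

**Step 13.** Loss of chemoselectivity in the hydroboration (attack at the strained E alkene or the side-chain alkene) is the risk. Fallback, from 20 back to 24, bypassing steps 12–14: Wittig methoxymethylenation of the ketone (Ph3P(CH2OMe)Cl, KN(SiMe3)2) gives the methyl trienol ether F6. Mild hydrolysis (oxalic acid, wet THF, 0 °C) should protonate the dienol ether kinetically at the α-carbon C1 and release the β,γ-unsaturated aldehyde 24.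

**Step 15.** Poor control of the C11=C1 geometry during O-acetylation is the main risk; enol acetates cannot be recycled cleanly. Fallback, from 24 back to 25: the extended enolate is trapped as the silyl trienol ether (t-BuMe2SiOTf, Et3N). The Z isomer F7 is separated, and the E isomer is hydrolysed back to 24 and recycled. F7 is converted into 25 by fluoride-triggered silicon-to-acetyl exchange (Ac2O, CsF, MeCN), which retains the enol geometry.

## Further compounds

F1 | step 11 | (2Z,4Z)-dienone isomer of 20 | O=C1/C=C\C=C(\C)C[C@@H]2OC(=O)[C@H]1[C@H]2[C@@H](C)CCC=C(C)C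
F2 | step 10 | 3,4-dichlorocyclobutane photoadduct of 17 (chloride configurations open) | O=C1[C@H]3C(Cl)C(Cl)[C@@]3(C)C[C@@H]2OC(=O)[C@H]1[C@H]2[C@@H](C)CCC=C(C)C
F3 | step 10 | C1 ethylene ketal of F2 | O1CCOC12[C@H]3C(Cl)C(Cl)[C@@]3(C)C[C@@H]4OC(=O)[C@H]2[C@H]4[C@@H](C)CCC=C(C)C
F4 | step 10 | C1 ethylene ketal of 19 | O1CCOC12[C@H]3C=C[C@@]3(C)C[C@@H]4OC(=O)[C@H]2[C@H]4[C@@H](C)CCC=C(C)C
F5 | step 8 | 3-acryloyl lactone (vinyl ketone from 15) | C=CC(=O)[C@H]1C(=O)O[C@@H](CC(C)=C)[C@@H]1[C@@H](C)CCC=C(C)C
F6 | step 13 | methyl trienol ether of 24 (C11=C1 geometry open) | COC=C1/C=C\C=C(/C)C[C@@H]2OC(=O)[C@H]1[C@H]2[C@@H](C)CCC=C(C)C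
F7 | step 15 | (Z)-tert-butyldimethylsilyl trienol ether of 24 | CC(C)(C)[Si](C)(C)O/C=C1/C=C\C=C(/C)C[C@@H]2OC(=O)[C@H]1[C@H]2[C@@H](C)CCC=C(C)C
A1 | alternative 1 | (4S,5S)-5-[(2E,5Z)-7-(tert-butyldimethylsilyloxy)-6-iodo-2-methylhepta-2,5-dien-1-yl]-4-[(2S)-6-methylhept-5-en-2-yl]oxolan-2-one | CC(C)(C)[Si](C)(C)OC/C(I)=C/C/C=C(\C)C[C@@H]1OC(=O)C[C@H]1[C@@H](C)CCC=C(C)C
A2 | alternative 1 | ring A lactone with C1=C2 and C4=C5 alkenes, C11 tert-butyldimethylsilyl ether | CC(C)(C)[Si](C)(C)OC/C1=C/C/C=C(\C)C[C@@H]2OC(=O)[C@H]1[C@H]2[C@@H](C)CCC=C(C)C
A3 | alternative 2 | bis(alkenyl iodide) lactone: (E)-3-iodo-2-methylprop-2-enyl on C7, (Z)-1-(tert-butyldimethylsilyloxy)-4-iodobut-3-en-2-yl on C9 | CC(C)(C)[Si](C)(C)OC[C@H](/C=C\I)[C@H]1C(=O)O[C@@H](C/C(C)=C/I)[C@@H]1[C@@H](C)CCC=C(C)C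
A4 | alternative 2 | Z,E-diene lactone, C11 tert-butyldimethylsilyl ether | CC(C)(C)[Si](C)(C)OC[C@@H]1/C=C\C=C(/C)C[C@@H]2OC(=O)[C@H]1[C@H]2[C@@H](C)CCC=C(C)C
A5 | alternative 3 | ten-membered Z,E-dienyl carbinol with mesylate on C1 (carbinol configuration open) | CS(=O)(=O)O[C@@H]1C(O)/C=C\C=C(/C)C[C@@H]2OC(=O)[C@H]1[C@H]2[C@@H](C)CCC=C(C)C
A6 | alternative 3 | ring A aldehyde, C11 formyl on C1 | O=C[C@@H]1/C=C\C=C(/C)C[C@@H]2OC(=O)[C@H]1[C@H]2[C@@H](C)CCC=C(C)C
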